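The target is disconnected at its bridge methine, the carbon (C1 of the 6-methylheptane-1,1-diyl chain) bonded to C6 of chroman ring A, C6 of chroman ring B and chain C2. Because this carbon lies between the C5 and C7 oxygens of ring A, it can begin as a C6 aldehyde. A 5-methylhexyl Grignard reagent adds, the alkoxide takes over the neighbouring C5 tert-butyl carbonate and expels it, and the magnesium phenoxide of ring B captures the resulting ortho-quinone methide at carbon. One flask thus forms both bridge bonds. The precursor is 5,7-dihydroxy-8-isobutyryl-2,2-dimethylchroman-6-carbaldehyde with a Boc carbonate on the C5 oxygen; ring B is the parent chroman without the formyl group.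

Key step: step 7

Assumption: ketone 1 and bromide 10 are taken as catalogue compounds, and magnesium-bound species are listed in their neutral, protonated form.

Step 1
Reactants: 1 2-methyl-1-(2,4,6-trihydroxyphenyl)propan-1-one
Product: 2 1-[4-(benzyloxy)-2,6-dihydroxyphenyl]-2-methylpropan-1-one
Conditions: BnBr (1.0 equiv), KHCO3 (1.2 equiv), DMF, 40 °C
Reagents that add atoms: benzyl bromide, BrCc1ccccc1
Why: Williamson etherification in which the C4 hydroxyl, para to the ketone and not hydrogen-bonded to it, is the most acidic and the only one the weak base ionises, so one equivalent of benzyl bromide should give mainly the 4-O-benzyl ether.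

Step 2
Reactants: 2 1-[4-(benzyloxy)-2,6-dihydroxyphenyl]-2-methylpropan-1-one; 3 3-methylbut-2-enal
Product: 5 1-[5-(benzyloxy)-7-hydroxy-2,2-dimethyl-2H-chromen-8-yl]-2-methylpropan-1-one, via oxatriene 4 (not isolated)
Conditions: 3 (1.1 equiv), ethylenediammonium diacetate (10 mol %), toluene, 110 °C
Reagents that add atoms: none
Why: Knoevenagel-type condensation of the enal at C3 gives oxatriene 4, whose oxa-6π electrocyclisation can only use an oxygen ortho to the ketone because the para oxygen is benzylated, which places the acyl group at C8 of the chromene.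

Step 3
Reactants: 5 1-[5-(benzyloxy)-7-hydroxy-2,2-dimethyl-2H-chromen-8-yl]-2-methylpropan-1-one
Product: 6 1-(5,7-dihydroxy-2,2-dimethylchroman-8-yl)-2-methylpropan-1-one (5,7-dihydroxy-8-isobutyryl-2,2-dimethylchroman)
Conditions: H2 (1 atm), 10% Pd/C, EtOAc/MeOH, rt
Reagents that add atoms: none
Why: Catalytic hydrogenation saturates the C3–C4 alkene and hydrogenolyses the benzyl ether in one operation, while the chelated, electron-rich aryl ketone is expected to survive at ambient pressure.

Step 4
Reactants: 6 1-(5,7-dihydroxy-2,2-dimethylchroman-8-yl)-2-methylpropan-1-one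
Product: 8 5,7-dihydroxy-8-isobutyryl-2,2-dimethylchroman-6-carbaldehyde, via iminium chloride 7 (not isolated)
Conditions: POCl3 (1.3 equiv), DMF (3 equiv), EtOAc, 0 °C → rt; then H2O, 50 °C
Reagents that add atoms: N,N-dimethylformamide, CN(C)C=O; water, O
Why: Vilsmeier–Haack formylation, in which the chloroiminium ion attacks C6, the only unsubstituted ring carbon and the one activated by two flanking hydroxyls, to give iminium salt 7 that water hydrolyses to the aldehyde.

Step 5
Reactants: 8 5,7-dihydroxy-8-isobutyryl-2,2-dimethylchroman-6-carbaldehyde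
Product: 9 tert-butyl (6-formyl-7-hydroxy-8-isobutyryl-2,2-dimethylchroman-5-yl) carbonate
Conditions: Boc2O (1.0 equiv), i-Pr2NEt (1.1 equiv), 4-(dimethylamino)pyridine (5 mol %), CH2Cl2, −20 → 0 °C
Reagents that add atoms: di-tert-butyl dicarbonate, CC(C)(C)OC(=O)OC(=O)OC(C)(C)C
Why: Nucleophile-catalysed O-acylation with one equivalent of Boc2O should favour the C5 hydroxyl, which is para to the ketone and less hindered than the C7 hydroxyl held between two carbonyl groups in a hydrogen bond to the ketone.

Step 6
Reactants: 10 1-bromo-5-methylhexane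
Product: 11 5-methylhexylmagnesium bromide
Conditions: Mg turnings (1.2 equiv), I2 (cat.), THF, rt → 45 °C; titrated before use
Reagents that add atoms: magnesium, [Mg]
Why: Grignard reagent formation by insertion of magnesium into a primary alkyl bromide is routine.

Step 7
Reactants: 9 tert-butyl (6-formyl-7-hydroxy-8-isobutyryl-2,2-dimethylchroman-5-yl) carbonate; 11 5-methylhexylmagnesium bromide; 6 1-(5,7-dihydroxy-2,2-dimethylchroman-8-yl)-2-methylpropan-1-one
Product: 15 6,6'-(6-methylheptane-1,1-diyl)bis(5,7-dihydroxy-8-isobutyryl-2,2-dimethylchroman), via alkoxide adduct 12 (not isolated), via benzylic carbonate 13 (not isolated), via ortho-quinone methide 14 (not isolated)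
Conditions: 9, THF, −78 °C; 11 (2.05 equiv), −78 °C, 1 h; then 6 (1.3 equiv) pre-treated with 11 (2.6 equiv) in THF at 0 °C, added at −78 °C; −78 °C → rt, 3 h; then 1 M aq. HCl, 0 °C
Reagents that add atoms: none
Why: The first equivalent of 11 deprotonates the C7 hydroxyl of 9 and the second adds to the C6 aldehyde (bridge–chain bond) to give alkoxide 12, which attacks the adjacent C5 carbonate through a six-membered transition state so that the Boc group moves to the benzylic oxygen (13); on warming, the freed C5 phenoxide expels tert-butyl carbonate to give ortho-quinone methide 14. The magnesium phenoxide of 6 then adds through C6, its only unsubstituted ring carbon, to the exocyclic carbon of 14 (bridge–aryl bond), and the dienone tautomerises back to the phenol. The closest known chemistry is the low-temperature generation of ortho-quinone methides from ortho-OBoc benzaldehydes and Grignard reagents with capture by a second nucleophile, joined to the familiar C-alkylation of phloroglucinol-type phenoxides by quinone methides. No ring is closed and no stereocentre results, because the bridge carbon ends with two identical aryl groups. The step needs the Grignard reagent to choose the aldehyde over both isobutyryl ketones and the carbonate, which should follow from the low temperature and from the ketones being flanked by two ortho oxygens and held as chelated, electron-rich magnesium phenoxides; C- rather than O-alkylation by 6 is favoured by the magnesium counter-ion.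

Compound list
1 | 2-methyl-1-(2,4,6-trihydroxyphenyl)propan-1-one | CC(C)C(=O)c1c(O)cc(O)cc1O | starting material
2 | 1-[4-(benzyloxy)-2,6-dihydroxyphenyl]-2-methylpropan-1-one | CC(C)C(=O)c1c(O)cc(OCc2ccccc2)cc1O | intermediate
3 | 3-methylbut-2-enal | CC(C)=CC=O | starting material
4 | 5-(benzyloxy)-3-hydroxy-2-isobutyryl-6-(3-methylbut-2-en-1-ylidene)cyclohexa-2,4-dien-1-one (alkene geometry not defined) | CC(C)C(=O)C1=C(O)C=C(OCc2ccccc2)C(=CC=C(C)C)C1=O | intermediate (not isolated)
5 | 1-[5-(benzyloxy)-7-hydroxy-2,2-dimethyl-2H-chromen-8-yl]-2-methylpropan-1-one | CC(C)C(=O)c1c(O)cc(OCc2ccccc2)c2C=CC(C)(C)Oc12 | intermediate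
6 | 1-(5,7-dihydroxy-2,2-dimethylchroman-8-yl)-2-methylpropan-1-one | CC(C)C(=O)c1c(O)cc(O)c2c1OC(C)(C)CC2 | intermediate
7 | [(5,7-dihydroxy-8-isobutyryl-2,2-dimethylchroman-6-yl)methylidene]dimethyliminium chloride | CC(C)C(=O)c1c(O)c(C=[N+](C)C)c(O)c2c1OC(C)(C)CC2.[Cl-] | intermediate (not isolated)
8 | 5,7-dihydroxy-8-isobutyryl-2,2-dimethylchroman-6-carbaldehyde | CC(C)C(=O)c1c(O)c(C=O)c(O)c2c1OC(C)(C)CC2 | intermediate
9 | tert-butyl (6-formyl-7-hydroxy-8-isobutyryl-2,2-dimethylchroman-5-yl) carbonate | CC(C)C(=O)c1c(O)c(C=O)c(OC(=O)OC(C)(C)C)c2c1OC(C)(C)CC2 | intermediate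
10 | 1-bromo-5-methylhexane | CC(C)CCCCBr | starting material
11 | 5-methylhexylmagnesium bromide | CC(C)CCCC[Mg]Br | intermediate
12 | tert-butyl [7-hydroxy-6-(1-hydroxy-6-methylheptyl)-8-isobutyryl-2,2-dimethylchroman-5-yl] carbonate (racemic; present as its magnesium alkoxide) | CC(C)CCCCC(O)c1c(OC(=O)OC(C)(C)C)c2c(c(C(=O)C(C)C)c1O)OC(C)(C)CC2 | intermediate (not isolated)
13 | tert-butyl [1-(5,7-dihydroxy-8-isobutyryl-2,2-dimethylchroman-6-yl)-6-methylheptyl] carbonate (racemic; present as its magnesium phenoxide) | CC(C)CCCCC(OC(=O)OC(C)(C)C)c1c(O)c2c(c(C(=O)C(C)C)c1O)OC(C)(C)CC2 | intermediate (not isolated)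
14 | 7-hydroxy-8-isobutyryl-2,2-dimethyl-6-(6-methylheptylidene)-3,4-dihydro-2H-chromen-5(6H)-one (alkene geometry not defined) | CC(C)CCCCC=C1C(=O)C2=C(OC(C)(C)CC2)C(C(=O)C(C)C)=C1O | intermediate (not isolated)
15 | 6,6'-(6-methylheptane-1,1-diyl)bis(5,7-dihydroxy-8-isobutyryl-2,2-dimethylchroman) (achiral) | CC(C)CCCCC(c1c(O)c2c(c(C(=O)C(C)C)c1O)OC(C)(C)CC2)c1c(O)c2c(c(C(=O)C(C)C)c1O)OC(C)(C)CC2 | target

Total step count: 7. Longest linear sequence: 6 steps (steps 1, 2, 3, 4, 5 and 7); step 6 is a one-step side branch.

Steps most likely to fail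

Step 7. The Grignard reagent may add sluggishly to the phenoxide-deactivated aldehyde or attack the carbonate instead. The alkyl-substituted quinone methide may also tautomerise to an ortho-alkenyl phenol, or be alkylated by any excess Grignard reagent, before the phenoxide captures it. The fallback sets out from 11 and 6 and returns at 15. Grignard reagent 11 is formylated with DMF (Bouveault aldehyde synthesis) to 6-methylheptanal F1. F1 is then condensed with two equivalents of chroman 6 under catalytic piperidinium acetate in CH2Cl2 at room temperature. This is a Knoevenagel condensation to the same quinone methide followed by conjugate C-alkylation by the second chroman, the classical aldehyde route to alkylidene-bridged acylphloroglucinol dimers.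

Step 5. Discrimination between the two hydrogen-bonded hydroxyls may be poor and over-acylation may occur. A carbonate on either ortho oxygen can be transferred in step 7, so a mixture of mono-carbonates would still converge; only double acylation is harmful. The fallback sets out from 8 and returns at 15. Aldehyde 8 is acylated exhaustively with excess Boc2O and 4-(dimethylamino)pyridine to di-tert-butyl (6-formyl-8-isobutyryl-2,2-dimethylchroman-5,7-diyl) bis(carbonate) F2, which has no acidic proton. F2 is coupled as in step 7 with just over one equivalent of 11 and the magnesium phenoxide of 6 to give the dimer still carrying one aryl carbonate, 7-O-Boc dimer F3 (racemic; a 5-O-Boc isomer would behave alike). The residual carbonate is cleaved with CF3CO2H in CH2Cl2 at 0 °C to give 15.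

Step 1. Mono-benzylation may be accompanied by over-alkylation to the dibenzyl ether and by C-benzylation of the electron-rich ring, and the mono-ether can undergo a second pyran annulation in step 2. The fallback sets out from 1 and returns at 6. Ketone 1 is dibenzylated on purpose (BnBr 2.2 equiv, K2CO3, DMF) to 1-[2,4-bis(benzyloxy)-6-hydroxyphenyl]-2-methylpropan-1-one F4; the last, chelated hydroxyl resists alkylation. The single remaining phenol is annulated with 3 (PhB(OH)2, AcOH, toluene, reflux) to 1-[5,7-bis(benzyloxy)-2,2-dimethyl-2H-chromen-8-yl]-2-methylpropan-1-one F5. Hydrogenation as in step 3 removes both benzyl groups and saturates the alkene to give 6.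

Further compounds
F1 | step 7 | 6-methylheptanal | CC(C)CCCCC=O
F2 | step 5 | di-tert-butyl (6-formyl-8-isobutyryl-2,2-dimethylchroman-5,7-diyl) bis(carbonate) | CC(C)C(=O)c1c(OC(=O)OC(C)(C)C)c(C=O)c(OC(=O)OC(C)(C)C)c2c1OC(C)(C)CC2
F3 | step 5 | tert-butyl {6-[1-(5,7-dihydroxy-8-isobutyryl-2,2-dimethylchroman-6-yl)-6-methylheptyl]-5-hydroxy-8-isobutyryl-2,2-dimethylchroman-7-yl} carbonate (racemic) | CC(C)CCCCC(c1c(O)c2c(c(C(=O)C(C)C)c1OC(=O)OC(C)(C)C)OC(C)(C)CC2)c1c(O)c2c(c(C(=O)C(C)C)c1O)OC(C)(C)CC2
F4 | step 1 | 1-[2,4-bis(benzyloxy)-6-hydroxyphenyl]-2-methylpropan-1-one | CC(C)C(=O)c1c(O)cc(OCc2ccccc2)cc1OCc1ccccc1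
F5 | step 1 | 1-[5,7-bis(benzyloxy)-2,2-dimethyl-2H-chromen-8-yl]-2-methylpropan-1-one | CC(C)C(=O)c1c(OCc2ccccc2)cc(OCc2ccccc2)c2C=CC(C)(C)Oc12
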